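The benzene ring C4a–C5–C6–C7–C8–C8a carries five substituents and is fused to the cyclohexane C1–C4. Its edge C6(O)–C7(CO2)–C8(H)–C8a is a hidden 3-alkoxy-2-pyrone-4-carboxylate, its edge C4a–C5(O) a hidden alkynylboronate, and C1–C2–C3–C4 links the two.
Cuts: (a) C5–O back to C5–B, and the free OH/CO2H groups back to benzyl derivatives; (b) C4a–C8a and C5–C6 together (pyrone/alkyne [4+2], CO2 put back), which opens both rings; (c) pyrone O–C8a and C7–C8 (lactonisation, Sonogashira coupling); (d) C1–C11 (Ireland–Claisen).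
Chain assembly: the acid C20/C11–C16 and an allylic alcohol holding C1–C5 are esterified and rearranged to join C1–C11. The propenyl stump is then cut to the ethynyl group C8a≡C8 and coupled with an oxalate-derived enol triflate (C7, C6).
Rings: the pyrone is built first as a sacrificial ring. The cyclohexane and the benzene ring then arise together in one thermal step, leaving only C–B oxidation and hydrogenolysis.
Stereochemistry: C4 comes from (R)-citronellal and C15 from (R)-3-bromo-2-methylpropan-1-ol. A CBS reduction sets a carbinol centre whose chirality is passed to C1 and C11 through the chair of the Ireland–Claisen step (E-alkene, Z-silyl ketene acetal).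

Key step: step 22

Assumption: the labels C1–C8a (tetralin), C11–C16 (side chain) and C20 (acetoxymethyl carbon) are used for all compounds. In these labels the target SMILES reads (1S,4R,11S,15S). CIP descriptors of intermediates change only where substituent ranks change, not the spatial arrangement.

Step 1
Reactants: 1 (R)-citronellal
Product: 3 (3R)-3,7-dimethyloct-6-en-1-yne, via alkenyl nonaflate 2 (not isolated)
Conditions: n-C4F9SO2F, phosphazene base BTPP (2.2 equiv), DMF, 0 °C → rt
Reagents that add atoms: nonafluorobutane-1-sulfonyl fluoride, FS(=O)(=O)C(F)(F)C(F)(F)C(F)(F)C(F)(F)F (its atoms stay only in 2)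
Why: One-pot enol nonaflation and base-induced β-elimination of an enolisable aldehyde should give the terminal alkyne without change of carbon count; only the CH2 next to the formyl group is deprotonated, so the methyl-bearing centre (later C4) is not touched.

Step 2
Reactants: 3 (3R)-3,7-dimethyloct-6-en-1-yne
Product: 4 [(3R)-3,7-dimethyloct-6-en-1-yn-1-yl]triisopropylsilane
Conditions: n-BuLi, THF, −78 °C; TIPSCl, → rt
Reagents that add atoms: chlorotriisopropylsilane, CC(C)[Si](Cl)(C(C)C)C(C)C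
Why: Deprotonation and C-silylation of a terminal alkyne; the bulky TIPS group should keep this alkyne (later C4a≡C5) silent towards amide base, hydride, methanolic carbonate and Pd/Cu until step 20.

Step 3
Reactants: 4 [(3R)-3,7-dimethyloct-6-en-1-yn-1-yl]triisopropylsilane
Product: 5 (4R)-4-methyl-6-(triisopropylsilyl)hex-5-ynal
Conditions: O3, CH2Cl2, −78 °C (dye indicator); Me2S, → rt
Reagents that add atoms: ozone, [O-][O+]=O
Why: Ozonolysis with reductive work-up: the electron-rich trisubstituted alkene is consumed much faster than the hindered silylalkyne, and the indicator stops the ozone feed at the end point.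

Step 4
Reactants: 5 (4R)-4-methyl-6-(triisopropylsilyl)hex-5-ynal; 6 1-(triphenyl-λ5-phosphanylidene)propan-2-one
Product: 7 (3E,7R)-7-methyl-9-(triisopropylsilyl)non-3-en-8-yn-2-one
Conditions: CH2Cl2, rt → 40 °C
Reagents that add atoms: none
Why: Wittig olefination with a stabilised acyl ylide, which is reliably E-selective with unbranched aliphatic aldehydes.

Step 5
Reactants: 7 (3E,7R)-7-methyl-9-(triisopropylsilyl)non-3-en-8-yn-2-one
Product: 8 (2S,3E,7R)-7-methyl-9-(triisopropylsilyl)non-3-en-8-yn-2-ol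
Conditions: (R)-Me-CBS (20 mol%), catecholborane, PhMe, −78 °C; aq. work-up
Reagents that add atoms: none
Why: CBS (oxazaborolidine-catalysed) reduction: the alkenyl residue acts as the large group and methyl as the small group, so the (R)-catalyst should deliver hydride to the face that gives the (2S)-carbinol, and catecholborane at −78 °C does not hydroborate the alkene or the alkyne.

Step 6
Reactants: 9 (2R)-3-bromo-2-methylpropan-1-ol
Product: 10 {[(2R)-3-bromo-2-methylpropoxy]methyl}benzene
Conditions: BnOC(=NH)CCl3, TfOH (cat.), cyclohexane/CH2Cl2, 0 °C → rt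
Reagents that add atoms: benzyl 2,2,2-trichloroacetimidate, N=C(OCc1ccccc1)C(Cl)(Cl)Cl
Why: Acid-catalysed O-benzylation with the trichloroacetimidate avoids an alkoxide, which would displace the bromide (oxetane) or eliminate HBr; the stereocentre is not involved.

Step 7
Reactants: 10 {[(2R)-3-bromo-2-methylpropoxy]methyl}benzene; 11 ethyl 4-bromobutanoate
Product: 13 ethyl (6S)-7-(benzyloxy)-6-methylheptanoate, via Grignard reagent 12 (not isolated)
Conditions: Mg, THF, reflux; slow addition to 11, Li2CuCl4 (3 mol%), NMP, THF, 0 °C → rt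
Reagents that add atoms: magnesium, [Mg] (stays only in 12)
Why: Copper-catalysed Kumada-type sp3–sp3 coupling of a primary alkylmagnesium bromide with a primary alkyl bromide; with NMP as co-solvent and slow addition of 12 the substitution should outrun attack on the ester.

Step 8
Reactants: 13 ethyl (6S)-7-(benzyloxy)-6-methylheptanoate
Product: 14 (6S)-7-(benzyloxy)-6-methylheptanoic acid
Conditions: LiOH, THF/MeOH/H2O, rt; 1 M HCl
Reagents that add atoms: lithium hydroxide, [Li+].[OH-]
Why: Saponification of an unhindered ethyl ester; the remote C15 centre and the benzyl ether are inert.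

Step 9
Reactants: 8 (2S,3E,7R)-7-methyl-9-(triisopropylsilyl)non-3-en-8-yn-2-ol; 14 (6S)-7-(benzyloxy)-6-methylheptanoic acid
Product: 15 (2S,3E,7R)-7-methyl-9-(triisopropylsilyl)non-3-en-8-yn-2-yl (6S)-7-(benzyloxy)-6-methylheptanoate
Conditions: DCC, DMAP (cat.), CH2Cl2, 0 °C → rt
Reagents that add atoms: none
Why: Steglich esterification; the carbinol C–O bond is not broken, so the (S)-configuration is kept.

Step 10
Reactants: 15 allylic ester
Product: 18 (2S,3R,4E)-2-[(4S)-5-(benzyloxy)-4-methylpentyl]-3-[(3R)-3-methyl-5-(triisopropylsilyl)pent-4-yn-1-yl]hex-4-enoic acid, via (Z)-silyl ketene acetal 16 (not isolated), via trimethylsilyl ester 17 (not isolated)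
Conditions: LDA, THF/DMPU, −78 °C; TMSCl; −78 °C → rt; 1 M HCl
Reagents that add atoms: chlorotrimethylsilane, C[Si](C)(C)Cl (silicon stays only in 16 and 17)
Why: Ireland–Claisen rearrangement: enolisation in THF/DMPU gives the Z(O)-enolate and hence the (Z)-silyl ketene acetal 16, which should rearrange through a chair with the carbinol methyl group equatorial, so that the (S)-C–O centre is traded suprafacially for the C1 centre (spatially that of the target; descriptor R here because propenyl ranks below C11) and the Z-acetal/E-alkene pairing places C2 and C12 syn along C20–C11–C1–C8a, that is (11S), next to a new E-propenyl group.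

Step 11
Reactants: 18 Claisen acid
Product: 19 (2S,3R,4E)-2-[(4S)-5-(benzyloxy)-4-methylpentyl]-3-[(3R)-3-methyl-5-(triisopropylsilyl)pent-4-yn-1-yl]hex-4-en-1-ol
Conditions: LiAlH4, Et2O, 0 °C → rt
Reagents that add atoms: none
Why: Hydride reduction of the carboxylic acid to the primary alcohol (C20); alkene, silylalkyne and benzyl ether are inert to LiAlH4 and no stereocentre is at risk.

Step 12
Reactants: 19 homoallylic alcohol
Product: 21 (3S,4S)-4-[(4S)-5-(benzyloxy)-4-methylpentyl]-3-[(3R)-3-methyl-5-(triisopropylsilyl)pent-4-yn-1-yl]oxolan-2-ol (anomeric mixture), via hydroxy aldehyde 20 (not isolated)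
Conditions: O3, CH2Cl2, −78 °C (dye indicator); Me2S, → rt
Reagents that add atoms: ozone, [O-][O+]=O
Why: Ozonolysis of the only alkene; the γ-hydroxy aldehyde 20 should close spontaneously to the five-membered lactol, which makes a protecting group at C20–OH unnecessary and keeps the concentration of the epimerisable C1 aldehyde low.

Step 13
Reactants: 21 lactol
Product: 22 (2S,3S)-2-[(4S)-5-(benzyloxy)-4-methylpentyl]-3-[(3R)-3-methyl-5-(triisopropylsilyl)pent-4-yn-1-yl]pent-4-yn-1-ol
Conditions: Ohira–Bestmann reagent, K2CO3, MeOH, rt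
Reagents that add atoms: dimethyl (1-diazo-2-oxopropyl)phosphonate, COP(=O)(OC)C(=[N+]=[N-])C(C)=O
Why: Seyferth–Gilbert homologation with the Ohira–Bestmann reagent, well known for lactols that open to hydroxy aldehydes: the diazoalkene loses N2 and a 1,2-hydride shift gives the terminal alkyne C8a≡C8, while the TIPS-alkyne survives K2CO3/MeOH.

Step 14
Reactants: 22 alkynol
Product: 23 (2S,3S)-2-[(4S)-5-(benzyloxy)-4-methylpentyl]-3-[(3R)-3-methyl-5-(triisopropylsilyl)pent-4-yn-1-yl]pent-4-yn-1-yl acetate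
Conditions: Ac2O, pyridine, DMAP (cat.), CH2Cl2, 0 °C → rt
Reagents that add atoms: acetic anhydride, CC(=O)OC(C)=O
Why: DMAP-catalysed acetylation of the only free hydroxyl group installs the C20 acetate of the target.

Step 15
Reactants: 24 benzyl alcohol; 25 tert-butyl bromoacetate
Product: 26 tert-butyl 2-(benzyloxy)acetate
Conditions: NaH, THF, 0 °C → rt
Reagents that add atoms: none
Why: Williamson ether synthesis on a reactive α-bromo ester; the tert-butyl ester resists transesterification by benzyloxide.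

Step 16
Reactants: 26 tert-butyl 2-(benzyloxy)acetate; 27 dibenzyl oxalate
Product: 28 1-benzyl 4-tert-butyl 3-(benzyloxy)-2-oxobutanedioate (keto/enol mixture)
Conditions: LiHMDS, THF, −78 °C; 27, −78 → 0 °C; 1 M HCl
Reagents that add atoms: none
Why: Crossed Claisen condensation: the oxalate cannot enolise and is the more electrophilic ester, so the lithium enolate of 26 should be acylated once and the acidic product stays protected as its enolate until the quench.

Step 17
Reactants: 28 keto diester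
Product: 29 1-benzyl 4-tert-butyl (2E)-3-(benzyloxy)-2-{[(trifluoromethyl)sulfonyl]oxy}but-2-enedioate
Conditions: LiOTf, Et3N, Tf2O, CH2Cl2, 0 °C
Reagents that add atoms: trifluoromethanesulfonic anhydride, O=S(=O)(OS(=O)(=O)C(F)(F)F)C(F)(F)F
Why: O-Triflation of a β-keto ester under lithium chelation: the enolate oxygen and the tert-butyl ester carbonyl are held on the same side of the double bond, which should fix OTf cis to CO2tBu (E by CIP), the geometry needed for the later lactonisation.

Step 18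
Reactants: 23 diyne acetate; 29 enol triflate
Product: 30 1-benzyl 4-tert-butyl (2Z)-3-(benzyloxy)-2-{(3S,4S,8S)-4-(acetoxymethyl)-9-(benzyloxy)-8-methyl-3-[(3R)-3-methyl-5-(triisopropylsilyl)pent-4-yn-1-yl]non-1-yn-1-yl}but-2-enedioate
Conditions: Pd(PPh3)4 (5 mol%), CuI (10 mol%), i-Pr2NEt, degassed THF, rt
Reagents that add atoms: none
Why: Sonogashira coupling of an electron-poor enol triflate with the terminal alkyne forms C7–C8 with retention of the alkene geometry; the TIPS-capped alkyne cannot react and a tertiary amine base avoids addition–elimination at the triflate.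

Step 19
Reactants: 30 enyne diester
Product: 32 benzyl 6-{(1S,2S,6S)-2-(acetoxymethyl)-7-(benzyloxy)-6-methyl-1-[(3R)-3-methyl-5-(triisopropylsilyl)pent-4-yn-1-yl]heptyl}-3-(benzyloxy)-2-oxo-2H-pyran-4-carboxylate, via enynoic acid 31 (not isolated)
Conditions: TFA/CH2Cl2, 0 °C → rt; concentrate; ZnBr2 (20 mol%), THF, rt
Reagents that add atoms: none
Why: Acidolysis of the tert-butyl ester followed by Lewis-acid-catalysed 6-endo-dig lactonisation of the (Z)-2-en-4-ynoic acid, a known entry to 6-alkyl-2-pyrones with zinc bromide (silver salts favour the 5-exo mode); oxygen attacks C8a, the δ-carbon of the conjugated acceptor.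

Step 20
Reactants: 32 TIPS-alkynyl pyrone
Product: 34 benzyl 6-{(1S,2S,6S)-2-(acetoxymethyl)-7-(benzyloxy)-6-methyl-1-[(3R)-3-methylpent-4-yn-1-yl]heptyl}-3-(benzyloxy)-2-oxo-2H-pyran-4-carboxylate, via silver acetylide 33 (not isolated)
Conditions: AgF (1.5 equiv), MeCN, rt, dark; 1 M HCl
Reagents that add atoms: silver(I) fluoride, [Ag+].[F-] (silver stays only in 33)
Why: Silver-fluoride-mediated protiodesilylation of a bulky silylalkyne proceeds without free base, so acetate, benzyl ester, pyrone and the acidic C1–H should be left alone.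

Step 21
Reactants: 34 terminal-alkyne pyrone; 35 pinacolborane
Product: 36 benzyl 6-{(1S,2S,6S)-2-(acetoxymethyl)-7-(benzyloxy)-6-methyl-1-[(3R)-3-methyl-5-(4,4,5,5-tetramethyl-1,3,2-dioxaborolan-2-yl)pent-4-yn-1-yl]heptyl}-3-(benzyloxy)-2-oxo-2H-pyran-4-carboxylate
Conditions: cyclic (alkyl)(amino)carbene–CuOTf (2.5 mol%), Et3N (5 mol%), PhMe, rt; filtration through dry Celite
Reagents that add atoms: none
Why: Catalytic dehydrogenative C(sp)–H borylation of a terminal alkyne with pinacolborane: a copper acetylide is borylated by HBpin and the copper hydride is quenched by the ammonium salt with loss of H2, so no stoichiometric base meets the esters or the pyrone.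

Step 22
Reactants: 36 pyrone alkynylboronate
Product: 38 benzyl (5R,8S)-8-[(2S,6S)-1-acetoxy-7-(benzyloxy)-6-methylheptan-2-yl]-3-(benzyloxy)-5-methyl-4-(4,4,5,5-tetramethyl-1,3,2-dioxaborolan-2-yl)-5,6,7,8-tetrahydronaphthalene-2-carboxylate, via bridged bicyclic lactone 37 (not isolated)
Conditions: o-dichlorobenzene (0.01 M), BHT (10 mol%), Ar, sealed tube, 180 °C
Reagents that add atoms: none
Why: The alkyne C4a≡C5 adds across pyrone C6/C3 (C8a/C6 of the target) in a thermal intramolecular [4+2] cycloaddition, helped by the LUMO-lowering 4-carboxylate, to give the 2-oxabicyclo[2.2.2]octadienone 37, which loses CO2 by retro-[4+2] and aromatises irreversibly. The closest known reactions are the intermolecular benzannulation of 2-pyrones with alkynyl pinacolboronates and the benzannulation of 2-pyrones that carry a tethered alkyne; the present substrate merges the two. The cyclohexane (C1–C4, C4a, C8a) closes through the C4a–C8a bond as the tether-enforced six-membered ring of a type-1 intramolecular Diels–Alder reaction, and the benzene ring closes through C4a–C8a and C5–C6 as the cycloaddition ring itself, completed by the cycloreversion. No stereocentre is created: the two bridgehead centres of 37 vanish with CO2, so attack on either diene face leads to the same product, and C1, C4, C11 and C15 are only carried along. The selectivity needed is regiochemical (boron on C5 next to the C6 ether, ester on C7, hydrogen on C8) and is fixed by the four-carbon tether, because the reversed orientation would demand a strained bridged ring. Neutral, degassed, base-free conditions are chosen so that C1–H next to the pyrone and the propargylic C4–H are not epimerised and the C–B bond is not protonated off.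

Step 23
Reactants: 38 tetralin C5-boronate
Product: 39 benzyl (5R,8S)-8-[(2S,6S)-1-acetoxy-7-(benzyloxy)-6-methylheptan-2-yl]-3-(benzyloxy)-4-hydroxy-5-methyl-5,6,7,8-tetrahydronaphthalene-2-carboxylate
Conditions: NaBO3·4H2O, THF/H2O, rt
Reagents that add atoms: sodium perborate, [Na+].[O-]OB=O
Why: Oxidation of an arylboronic ester by 1,2-aryl migration from boron to peroxide oxygen places the hydroxyl group exactly at C5; perborate is mild enough for the acetate and the benzyl ester.

Step 24
Reactants: 39 C5 phenol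
Product: 40 (5R,8S)-8-[(2S,6S)-1-acetoxy-7-hydroxy-6-methylheptan-2-yl]-3,4-dihydroxy-5-methyl-5,6,7,8-tetrahydronaphthalene-2-carboxylic acid (target)
Conditions: H2 (1 atm), 10% Pd/C, EtOAc/EtOH, rt
Reagents that add atoms: none
Why: Catalytic hydrogenolysis removes the C16 benzyl ether, the C6 aryl benzyl ether and the C7 benzyl ester in one operation; acetate, arene and all four stereocentres are unaffected.

Compound list
1 | (R)-citronellal, (3R)-3,7-dimethyloct-6-enal | CC(C)=CCC[C@@H](C)CC=O | starting material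
2 | (3R)-3,7-dimethylocta-1,6-dien-1-yl nonafluorobutane-1-sulfonate (E/Z mixture) | CC(C)=CCC[C@@H](C)C=COS(=O)(=O)C(F)(F)C(F)(F)C(F)(F)C(F)(F)F | intermediate
3 | (3R)-3,7-dimethyloct-6-en-1-yne | CC(C)=CCC[C@@H](C)C#C | intermediate
4 | [(3R)-3,7-dimethyloct-6-en-1-yn-1-yl]triisopropylsilane | CC(C)=CCC[C@@H](C)C#C[Si](C(C)C)(C(C)C)C(C)C | intermediate
5 | (4R)-4-methyl-6-(triisopropylsilyl)hex-5-ynal | O=CCC[C@@H](C)C#C[Si](C(C)C)(C(C)C)C(C)C | intermediate
6 | 1-(triphenyl-λ5-phosphanylidene)propan-2-one | CC(=O)C=P(c1ccccc1)(c1ccccc1)c1ccccc1 | starting material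
7 | (3E,7R)-7-methyl-9-(triisopropylsilyl)non-3-en-8-yn-2-one | CC(=O)/C=C/CC[C@@H](C)C#C[Si](C(C)C)(C(C)C)C(C)C | intermediate
8 | (2S,3E,7R)-7-methyl-9-(triisopropylsilyl)non-3-en-8-yn-2-ol | C[C@H](O)/C=C/CC[C@@H](C)C#C[Si](C(C)C)(C(C)C)C(C)C | intermediate
9 | (2R)-3-bromo-2-methylpropan-1-ol | BrC[C@H](C)CO | starting material
10 | {[(2R)-3-bromo-2-methylpropoxy]methyl}benzene | BrC[C@H](C)COCc1ccccc1 | intermediate
11 | ethyl 4-bromobutanoate | CCOC(=O)CCCBr | starting material
12 | [(2R)-3-(benzyloxy)-2-methylpropyl]magnesium bromide | Br[Mg]C[C@H](C)COCc1ccccc1 | intermediate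
13 | ethyl (6S)-7-(benzyloxy)-6-methylheptanoate | CCOC(=O)CCCC[C@H](C)COCc1ccccc1 | intermediate
14 | (6S)-7-(benzyloxy)-6-methylheptanoic acid | OC(=O)CCCC[C@H](C)COCc1ccccc1 | intermediate
15 | (2S,3E,7R)-7-methyl-9-(triisopropylsilyl)non-3-en-8-yn-2-yl (6S)-7-(benzyloxy)-6-methylheptanoate | C[C@H](OC(=O)CCCC[C@H](C)COCc1ccccc1)/C=C/CC[C@@H](C)C#C[Si](C(C)C)(C(C)C)C(C)C | intermediate
16 | (Z)-O-trimethylsilyl ketene acetal of 15 (C12 chain cis to OSiMe3) | C[C@H](O/C(O[Si](C)(C)C)=C/CCC[C@H](C)COCc1ccccc1)/C=C/CC[C@@H](C)C#C[Si](C(C)C)(C(C)C)C(C)C | intermediate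
17 | trimethylsilyl ester of acid 18 | C[Si](C)(C)OC(=O)[C@@H](CCC[C@H](C)COCc1ccccc1)[C@H](CC[C@@H](C)C#C[Si](C(C)C)(C(C)C)C(C)C)/C=C/C | intermediate
18 | (2S,3R,4E)-2-[(4S)-5-(benzyloxy)-4-methylpentyl]-3-[(3R)-3-methyl-5-(triisopropylsilyl)pent-4-yn-1-yl]hex-4-enoic acid | OC(=O)[C@@H](CCC[C@H](C)COCc1ccccc1)[C@H](CC[C@@H](C)C#C[Si](C(C)C)(C(C)C)C(C)C)/C=C/C | intermediate
19 | (2S,3R,4E)-2-[(4S)-5-(benzyloxy)-4-methylpentyl]-3-[(3R)-3-methyl-5-(triisopropylsilyl)pent-4-yn-1-yl]hex-4-en-1-ol | OC[C@@H](CCC[C@H](C)COCc1ccccc1)[C@H](CC[C@@H](C)C#C[Si](C(C)C)(C(C)C)C(C)C)/C=C/C | intermediate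
20 | (2S,3S)-3-[(4S)-5-(benzyloxy)-4-methylpentyl]-4-hydroxy-2-[(3R)-3-methyl-5-(triisopropylsilyl)pent-4-yn-1-yl]butanal | OC[C@@H](CCC[C@H](C)COCc1ccccc1)[C@H](CC[C@@H](C)C#C[Si](C(C)C)(C(C)C)C(C)C)C=O | intermediate
21 | (3S,4S)-4-[(4S)-5-(benzyloxy)-4-methylpentyl]-3-[(3R)-3-methyl-5-(triisopropylsilyl)pent-4-yn-1-yl]oxolan-2-ol (anomeric mixture) | OC1OC[C@@H](CCC[C@H](C)COCc2ccccc2)[C@@H]1CC[C@@H](C)C#C[Si](C(C)C)(C(C)C)C(C)C | intermediate
22 | (2S,3S)-2-[(4S)-5-(benzyloxy)-4-methylpentyl]-3-[(3R)-3-methyl-5-(triisopropylsilyl)pent-4-yn-1-yl]pent-4-yn-1-ol | OC[C@@H](CCC[C@H](C)COCc1ccccc1)[C@H](CC[C@@H](C)C#C[Si](C(C)C)(C(C)C)C(C)C)C#C | intermediate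
23 | acetate of 22 | CC(=O)OC[C@@H](CCC[C@H](C)COCc1ccccc1)[C@H](CC[C@@H](C)C#C[Si](C(C)C)(C(C)C)C(C)C)C#C | intermediate
24 | benzyl alcohol | OCc1ccccc1 | starting material
25 | tert-butyl bromoacetate | CC(C)(C)OC(=O)CBr | starting material
26 | tert-butyl 2-(benzyloxy)acetate | CC(C)(C)OC(=O)COCc1ccccc1 | intermediate
27 | dibenzyl oxalate | O=C(OCc1ccccc1)C(=O)OCc1ccccc1 | starting material
28 | 1-benzyl 4-tert-butyl 3-(benzyloxy)-2-oxobutanedioate (keto/enol mixture, labile centre) | O=C(OCc1ccccc1)C(=O)C(OCc1ccccc1)C(=O)OC(C)(C)C | intermediate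
29 | 1-benzyl 4-tert-butyl (2E)-3-(benzyloxy)-2-{[(trifluoromethyl)sulfonyl]oxy}but-2-enedioate (OTf cis to CO2tBu) | O=C(OCc1ccccc1)/C(OS(=O)(=O)C(F)(F)F)=C(OCc1ccccc1)/C(=O)OC(C)(C)C | intermediate
30 | 1-benzyl 4-tert-butyl (2Z)-3-(benzyloxy)-2-{(3S,4S,8S)-4-(acetoxymethyl)-9-(benzyloxy)-8-methyl-3-[(3R)-3-methyl-5-(triisopropylsilyl)pent-4-yn-1-yl]non-1-yn-1-yl}but-2-enedioate (alkynyl cis to CO2tBu) | CC(=O)OC[C@@H](CCC[C@H](C)COCc1ccccc1)[C@H](CC[C@@H](C)C#C[Si](C(C)C)(C(C)C)C(C)C)C#C/C(C(=O)OCc1ccccc1)=C(OCc1ccccc1)\C(=O)OC(C)(C)C | intermediate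
31 | free C4 acid of 30, a (Z)-2-en-4-ynoic acid | CC(=O)OC[C@@H](CCC[C@H](C)COCc1ccccc1)[C@H](CC[C@@H](C)C#C[Si](C(C)C)(C(C)C)C(C)C)C#C/C(C(=O)OCc1ccccc1)=C(OCc1ccccc1)\C(=O)O | intermediate
32 | benzyl 6-{(1S,2S,6S)-2-(acetoxymethyl)-7-(benzyloxy)-6-methyl-1-[(3R)-3-methyl-5-(triisopropylsilyl)pent-4-yn-1-yl]heptyl}-3-(benzyloxy)-2-oxo-2H-pyran-4-carboxylate | CC(=O)OC[C@@H](CCC[C@H](C)COCc1ccccc1)[C@H](CC[C@@H](C)C#C[Si](C(C)C)(C(C)C)C(C)C)c1cc(C(=O)OCc2ccccc2)c(OCc2ccccc2)c(=O)o1 | intermediate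
33 | silver acetylide of 34 | CC(=O)OC[C@@H](CCC[C@H](C)COCc1ccccc1)[C@H](CC[C@@H](C)C#C[Ag])c1cc(C(=O)OCc2ccccc2)c(OCc2ccccc2)c(=O)o1 | intermediate
34 | benzyl 6-{(1S,2S,6S)-2-(acetoxymethyl)-7-(benzyloxy)-6-methyl-1-[(3R)-3-methylpent-4-yn-1-yl]heptyl}-3-(benzyloxy)-2-oxo-2H-pyran-4-carboxylate | CC(=O)OC[C@@H](CCC[C@H](C)COCc1ccccc1)[C@H](CC[C@@H](C)C#C)c1cc(C(=O)OCc2ccccc2)c(OCc2ccccc2)c(=O)o1 | intermediate
35 | pinacolborane | B1OC(C)(C)C(C)(C)O1 | starting material
36 | benzyl 6-{(1S,2S,6S)-2-(acetoxymethyl)-7-(benzyloxy)-6-methyl-1-[(3R)-3-methyl-5-(4,4,5,5-tetramethyl-1,3,2-dioxaborolan-2-yl)pent-4-yn-1-yl]heptyl}-3-(benzyloxy)-2-oxo-2H-pyran-4-carboxylate | CC(=O)OC[C@@H](CCC[C@H](C)COCc1ccccc1)[C@H](CC[C@@H](C)C#CB2OC(C)(C)C(C)(C)O2)c3cc(C(=O)OCc4ccccc4)c(OCc5ccccc5)c(=O)o3 | intermediate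
37 | 2-oxabicyclo[2.2.2]octa-5,7-dien-3-one cycloadduct fused to the new cyclohexane (bridgeheads C8a and C6, either facial isomer) | CC(=O)OC[C@@H](CCC[C@H](C)COCc1ccccc1)[C@@H]2CC[C@@H](C)C3=C(B4OC(C)(C)C(C)(C)O4)C5(OCc6ccccc6)C(=O)OC23C=C5C(=O)OCc7ccccc7 | intermediate
38 | benzyl (5R,8S)-8-[(2S,6S)-1-acetoxy-7-(benzyloxy)-6-methylheptan-2-yl]-3-(benzyloxy)-5-methyl-4-(4,4,5,5-tetramethyl-1,3,2-dioxaborolan-2-yl)-5,6,7,8-tetrahydronaphthalene-2-carboxylate | CC(=O)OC[C@@H](CCC[C@H](C)COCc1ccccc1)[C@@H]2CC[C@@H](C)c3c2cc(C(=O)OCc4ccccc4)c(OCc5ccccc5)c3B6OC(C)(C)C(C)(C)O6 | intermediate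
39 | benzyl (5R,8S)-8-[(2S,6S)-1-acetoxy-7-(benzyloxy)-6-methylheptan-2-yl]-3-(benzyloxy)-4-hydroxy-5-methyl-5,6,7,8-tetrahydronaphthalene-2-carboxylate | CC(=O)OC[C@@H](CCC[C@H](C)COCc1ccccc1)[C@@H]2CC[C@@H](C)c3c2cc(C(=O)OCc4ccccc4)c(OCc5ccccc5)c3O | intermediate
40 | (5R,8S)-8-[(2S,6S)-1-acetoxy-7-hydroxy-6-methylheptan-2-yl]-3,4-dihydroxy-5-methyl-5,6,7,8-tetrahydronaphthalene-2-carboxylic acid, CNP0191669.1 | CC(=O)OC[C@@H](CCC[C@H](C)CO)[C@@H]1CC[C@@H](C)c2c1cc(C(=O)O)c(O)c2O | target

Total step count: 24.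
Longest linear sequence: 18 steps from (R)-citronellal (steps 1–5, 9–14, 18–24). Steps 6–8 and 15–17 are side branches.

Steps most likely to fail

1. Step 22.
- What may go wrong: the hindered, boron-bearing alkyne may add too slowly. Protodeboronation, or epimerisation at C1 on long heating, could then overtake ring closure.
- Fallback: it sets out from 34 and comes back at 38. The terminal alkyne itself is heated (o-dichlorobenzene, 160–180 °C). This is the established benzannulation of a 2-pyrone with a tethered alkyne, now with a smaller dienophile, and should give the C5-unsubstituted tetralin F1. NBS in MeCN in the dark should then brominate C5, the only free position activated by the C6 ether (ortho) and by both ring alkyl groups, to give the C5 bromide F2. Miyaura borylation (B2pin2, Pd(dppf)Cl2, KOAc, dioxane, 90 °C) leads to 38.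

2. Step 21.
- What may go wrong: hydride may be transferred from the copper hydride or from HBpin to the electron-poor pyrone, or the alkyne may be hydroborated in place of C–H borylation.
- Fallback: it sets out from 34 and comes back at 36, without any hydride source. NIS with catalytic AgNO3 in acetone should give the iodoalkyne F3. Iodine–magnesium exchange with i-PrMgCl·LiCl at −78 °C is much faster than attack on esters at that temperature and gives the alkynylmagnesium chloride F4. This is trapped at once with 2-isopropoxy-4,4,5,5-tetramethyl-1,3,2-dioxaborolane as the isopropoxyborate F5. Anhydrous HCl in ether collapses F5 to 36.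

3. Step 19.
- What may go wrong: the carboxylate may close in the 5-exo-dig mode on C8 to an alkylidene butenolide instead of closing 6-endo on C8a.
- Fallback: it sets out from 30 and comes back at 32 by electrophilic rather than Lewis-acid cyclisation. ICl in CH2Cl2 at rt should activate the alkyne as an iodonium ion. The ester carbonyl oxygen opens this ion at C8a with loss of the tert-butyl group, giving the 5-iodo-2-pyrone F6. Palladium-catalysed formate reduction (Pd(OAc)2, PPh3, HCO2H, Et3N, DMF) removes the iodine and gives 32.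

Further compounds
F1 | step 22 | benzyl (5R,8S)-8-[(2S,6S)-1-acetoxy-7-(benzyloxy)-6-methylheptan-2-yl]-3-(benzyloxy)-5-methyl-5,6,7,8-tetrahydronaphthalene-2-carboxylate | CC(=O)OC[C@@H](CCC[C@H](C)COCc1ccccc1)[C@@H]2CC[C@@H](C)c3c2cc(C(=O)OCc4ccccc4)c(OCc5ccccc5)c3
F2 | step 22 | benzyl (5R,8S)-8-[(2S,6S)-1-acetoxy-7-(benzyloxy)-6-methylheptan-2-yl]-3-(benzyloxy)-4-bromo-5-methyl-5,6,7,8-tetrahydronaphthalene-2-carboxylate | CC(=O)OC[C@@H](CCC[C@H](C)COCc1ccccc1)[C@@H]2CC[C@@H](C)c3c2cc(C(=O)OCc4ccccc4)c(OCc5ccccc5)c3Br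
F3 | step 21 | iodoalkyne of 34 (C5–I) | CC(=O)OC[C@@H](CCC[C@H](C)COCc1ccccc1)[C@H](CC[C@@H](C)C#CI)c2cc(C(=O)OCc3ccccc3)c(OCc4ccccc4)c(=O)o2
F4 | step 21 | alkynylmagnesium chloride of 34 | CC(=O)OC[C@@H](CCC[C@H](C)COCc1ccccc1)[C@H](CC[C@@H](C)C#C[Mg]Cl)c2cc(C(=O)OCc3ccccc3)c(OCc4ccccc4)c(=O)o2
F5 | step 21 | chloromagnesium alkynyl(isopropoxy)pinacolborate | CC(=O)OC[C@@H](CCC[C@H](C)COCc1ccccc1)[C@H](CC[C@@H](C)C#C[B-]2(OC(C)C)OC(C)(C)C(C)(C)O2)c3cc(C(=O)OCc4ccccc4)c(OCc5ccccc5)c(=O)o3.[Mg+2].[Cl-]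
F6 | step 19 | 5-iodo derivative of pyrone 32 | CC(=O)OC[C@@H](CCC[C@H](C)COCc1ccccc1)[C@H](CC[C@@H](C)C#C[Si](C(C)C)(C(C)C)C(C)C)c1oc(=O)c(OCc2ccccc2)c(C(=O)OCc2ccccc2)c1I
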